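The runs are simulated with made-up constants; noise was put on by code.

Count turnovers first: every flask holds the same 6.6 mM of free catalyst, so a charge of substrate divided by it is a number of turnovers charged per catalyst.

in all of them: partner 0.825 M; free catalyst 6.6 mM

|  | substrate | remark | time |
|---|---|---|---|
| elm | 0.10 M (in portions, 4) | run made earlier; portions every 12 s |  |
| ash | 1.4 M (in portions, 4) | run made earlier; portions every 12 s |  |
| dusk | 1.0 M (in portions, 4) | the portions of substrate follow each other after 12 s, the first at the start | 12 min |
| dawn | 0.60 M (in portions, 4) | the portions of substrate follow each other after 12 s, the first at the start | 12 min |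
| spring | 0.33 M (in portions, 4) | the portions of substrate follow each other after 12 s, the first at the start | 12 min |
| noon | 0.080 M (in portions, 4) | the portions of substrate follow each other after 12 s, the first at the start | 12 min |
| midnight | 0.20 M (in portions, 4) | the portions of substrate follow each other after 12 s, the first at the start | 12 min |

| run | time / min | product / % |
|---|---|---|
| elm | 1.33 | 18.5 |
| elm | 2.50 | 36.6 |
| elm | 4.00 | 53.7 |
| elm | 5.00 | 63.1 |
| elm | 6.00 | 70.2 |
| ash | 0.500 | 2.1 |
| ash | 0.833 | 3.9 |
| ash | 1.50 | 8.4 |
| ash | 3.00 | 16.2 |
| ash | 6.00 | 30.2 |

(scatter of a reading: 0.3 percentage points)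

* the flasks put in order of amount of product, in percent of the substrate charged, best first, at 12 min (dusk / dawn / spring / noon / midnight)
* the amount of product, in percent of the substrate charged of the flask you put first, at 12 min
* the amount of product, in percent of the substrate charged of the flask you put last, at 12 min

I read two rates from the earlier runs. In elm, with partner at 0.825 M against 0.10 M of substrate, the logarithm of the substrate left fell at 0.215 min⁻¹, a pseudo-first-order rate. In ash, product rose on average at 0.0715 M min⁻¹, which I took as a ceiling of 10.8 min⁻¹ per catalyst charged. Their ratio, 50.3, I called the crossover count: the turnovers charged at which the time to work through the charge at the ceiling equals the first-order time, one over the first-order rate.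

My rule added two times: the logarithm of charged over left, divided by the first-order rate, plus the turnovers made, divided by the ceiling. Noon charges 12.1 turnovers, fewer than the crossover count, and dusk charges 152, more than it. At a given percent the second time of my sum is longer for dusk than for noon, so I ranked the flasks by rising charge, smallest first. Partner is the limiting reagent in dusk, at 0.825 M against 1.0 M. My sum took dusk to the forecast's 57% in 11.9 min, close to the time allowed. It took noon to 92.2% in 12.9 min, longer than 12 min, so my noon stood slightly below the forecast's.

The forecast gave noon > midnight > spring > dawn > dusk, with 92.2% and 57%, on the ground that “Percent yield therefore falls as the charge rises”.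

The simulation gave noon > midnight > spring > dawn > dusk, with 92.7% and 59.0%.

    catalyst intermediate C → free catalyst + product (k = 0.670 s⁻¹)
    substrate + free catalyst ⇌ catalyst intermediate A (K = 2.70 L mol⁻¹, k = 1.01 L mol⁻¹ s⁻¹)
    partner + catalyst intermediate A ⇌ catalyst intermediate B (K = 10.1 L mol⁻¹, k = 0.705 L mol⁻¹ s⁻¹)
    catalyst intermediate B ⇌ released group + catalyst intermediate C (K = 28.0 M, k = 58.0 s⁻¹)

For dusk's 59.0%, my sum needs 12.4 min. The neighbouring flask was dusk with 0.33 M of partner in place of 0.825 M, and it gave 28.0%. I kept the first-order rate for that neighbour and scaled the ceiling with partner, which lowers the crossover count to 20.1. Its 28.0% then needs, by my sum, 11.3 min. At 12.0 min, that neighbour held 72% of its substrate and 15% of its partner, unbound.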